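The meeting started from late times, to see what a run's contents come to once its readings stand flat. The chair showed the ash run, which reads 61.8 % at 80.0 s and 61.3 % at 120 s, and recalled the candidate steps: a first exchange of starting complex with incoming ligand, a reversible second exchange, and a loss of starting complex with leaving ligand to side product.

| flask | starting complex | incoming ligand | leaving ligand | remark | time |
|---|---|---|---|---|---|
| elm | 5.0 × 10⁻⁴ M | 0.15 mM | 1 mM | run made earlier |  |
| ash | 5.0 × 10⁻⁴ M | 1.5 mM | 1 mM | run made earlier |  |
| beta | 5.0 × 10⁻⁴ M | 0.250 mM | 1.00 mM |  | 2.0 min |
| alpha | 5.0 × 10⁻⁴ M | 0.600 mM | 1.00 mM |  | 2.0 min |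
| epsilon | 5.0 × 10⁻⁴ M | 2.00 mM | 1.00 mM |  | 2.0 min |

| run | time / s | complex with one exchanged / % |
|---|---|---|
| elm | 15.0 | 21.9 |
| elm | 40.0 | 28.1 |
| elm | 80.0 | 29.7 |
| elm | 120 | 28.0 |
| ash | 15.0 | 62.1 |
| ash | 40.0 | 61.3 |
| ash | 80.0 | 61.8 |
| ash | 120 | 61.3 |

(scatter of a reading: 1 percentage point)

- candidate steps: starting complex + incoming ligand -> leaving ligand + complex with one exchanged; complex with one exchanged + incoming ligand <-> leaving ligand + complex with two exchanged; leaving ligand + starting complex -> side product

- complex with one exchanged at the end, in percent of the starting complex charged, for each flask in turn (beta, alpha, epsilon)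

One member took the mean ash plateau, 61.6 %, and assumed that the remaining 38.4 % was complex with two exchanged. Each exchange spends one incoming ligand and frees one leaving ligand, so ash held 0.808 mM of incoming ligand and 1.69 mM of leaving ligand. That gave 1.30. This exchange quotient, two exchanged times leaving ligand over one exchanged times incoming ligand, is the second exchange's equilibrium constant as read; its logarithm is 0.115.

The member then worked epsilon in powers of ten. Trying 0.5 of the complex as twice exchanged leaves 1.25 mM of incoming ligand and 1.75 mM of leaving ligand. The logarithm of two exchanged over one exchanged is then −0.0309, a ratio of 0.931, so one exchanged is 51.8 %.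

A second member argued that in alpha the excess of incoming ligand, 0.100 mM, divides between free ligand and second exchange. The exchange quotient makes complex with two exchanged over free incoming ligand equal to the quotient times complex with one exchanged over leaving ligand. This member set side product aside and took complex with one exchanged as about 5.0 × 10⁻⁴ M and leaving ligand as about 1.50 mM, which gave a ratio of 0.435. So 30.3 % of the excess goes to the second exchange, and complex with one exchanged ends at 93.9 % by this member's reckoning. For beta, the chair noted that incoming ligand is the limiting reagent, and its charge allows 50.0 %.

The forecast gave 48.5 %, 89.5 % and 51.5 % for beta, alpha and epsilon, holding that the ash plateau “indicates a fast second-exchange equilibrium”. It stands lower than the second member's alpha figure.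

The flasks give 49.2 %, 82.2 % and 51.9 % for beta, alpha and epsilon. At 2.00 min, alpha held 9.53 % of side product and 7.70 % of complex with two exchanged.

    starting complex + incoming ligand → leaving ligand + complex with one exchanged (k = 227 /M/s)
    complex with one exchanged + incoming ligand ⇌ leaving ligand + complex with two exchanged (K = 1.20, k = 98.1 /M/s)
    leaving ligand + starting complex → side product (k = 5.17 /M/s)

At alpha's end, with 0.112 mM of incoming ligand and 1.44 mM of leaving ligand, the exchange quotient is 1.20. At epsilon's end, with 1.28 mM of incoming ligand, 1.71 mM of leaving ligand and 46.4 % of complex with two exchanged, it is 1.20.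

(The numbers in the tables come from a simulation with made-up constants; scatter was added.)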